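## Structural features

Hansfordiol B (16) is an achiral 5-alkylresorcinol: one benzene ring (ring A) with hydroxyl groups at C1 and C3 and one unbranched C17 chain at C5. The chain is joined to ring A through C1′ by an aryl–C(sp3) bond, runs through fifteen methylene groups (C1′–C15′) and ends in a methyl ketone (C16′ carbonyl, C17′ methyl). There is no stereocenter and no stereogenic double bond, so no stereocenters stand next to each other and nothing has to be controlled in three dimensions. The fragile groups are the free resorcinol and the methyl ketone. The resorcinol is electron-rich, C-nucleophilic at C2, C4 and C6, and prone to oxidation and to acid-catalysed condensation with carbonyl compounds. The ketone is enolizable and electrophilic and cannot coexist with a carbanion at the other chain end. The real difficulty is the all-meta pattern of ring A: each substituent is meta to the other two, so the C5–C1′ bond cannot be made by electrophilic substitution on a resorcinol and is normally bought in a 3,5-dioxygenated arene. The key step exploits the strict alternation C1(O), C2(H), C3(O), C4(H), C5(chain), C6(H): it is the sum of a four-carbon unit C1–C6–C5–C4 (a 3-substituted cyclobutenone: carbonyl C1, CH2 C6, chain-bearing C5, CH C4) and a two-carbon unit C2–C3 (an ynol ether whose oxygen-bearing carbon becomes C3). In one sentence: ring A is made in a thermal pericyclic cascade from the chain-bearing cyclobutenone 9 and the two-carbon ynol ether 10.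

## Logic of the disconnections

16 ⇒ 15. The only bond cut is the O–CH2 bond of the ethyl ether on the C3 oxygen of ring A. The key step delivers the C1 oxygen as a phenol and the C3 oxygen as an ether, so one dealkylation is the price of the annulation. There is no gain in skeletal simplicity. The forward step must remove the ethyl group without harming the C16′ ketone or the electron-rich ring.

15 ⇒ 9 + 10 (key disconnection). Ring A is cut at C1–C2 and C3–C4, which releases C2–C3 with its ethoxy group as 10. C1 is then rejoined to C4, so that C1, C6, C5 and C4 become the four-membered enone ring of 9. Cutting here removes the aromatic ring and with it the all-meta problem: the chain sits on the one substituted sp2 carbon of a small ring, and each oxygen comes from a different partner. The gain is from a 1,3,5-trisubstituted arene to a monosubstituted four-membered ring plus a purchased alkyne. The forward step must form C1–C2 and C3–C4 in one orientation only and must capture a transient ketene faster than it is lost.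

9 ⇒ 4 + 5. The bond between chain carbon C1′ and the substituted ring carbon of 9 is cut, and the C16′ ketone is returned to its dioxolane. The four-membered ring then comes from 5, whose ethoxy-bearing carbon is the latent carbonyl of 9 and whose carbonyl carbon is attacked by the chain carbanion 6 made from 4; 7 and 8 are passed through in the acid work-up. The gain is that the ring is bought and the whole chain arrives as one nucleophile. The forward step needs 1,2-addition, a quench of the cyclobutenolate before it can ring-open, and an acid treatment that transposes the carbonyl and frees the ketone without destroying the strained enone.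

4 ⇒ 3. The two C–O bonds of the dioxolane at C16′ are cut. The only reason is that a Grignard reagent cannot be made next to a free ketone. The forward step must ketalize without touching the C–Br bond.

3 ⇒ 1. The C16′–C17′ bond is cut: the methyl group is added to the carboxyl carbon of 1 through 2. Compound 1 already holds C1′ to C16′ in one chain with the two ends differentiated, so no chain-building step is needed. The forward step must stop at the ketone and leave the primary bromide alone.

## Other disconnections considered

Alternative 1: This is the first disconnection that comes to mind. The cut is the C1′–C2′ bond next to ring A, made as an alkene. The forward key step would be a Wittig olefination of purchased 3,5-dimethoxybenzaldehyde with the ylide of [14-(2-methyl-1,3-dioxolan-2-yl)tetradecyl]triphenylphosphonium bromide A1. It would give the styrene 2-[(14Z)-15-(3,5-dimethoxyphenyl)pentadec-14-en-1-yl]-2-methyl-1,3-dioxolane A2, which hydrogenation over Pd/C and BBr3 would carry to the target. The plan should work. It is set aside for two reasons: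
- Ring A with its all-meta pattern is bought, so the key step solves only a chain-joining problem.
- A1 needs a C15 ω-bromo chain (from purchased 15-pentadecanolide through lactone opening, ketone formation, ketalization and phosphonium salt formation). The sequence comes to about seven operations, one of them a hydrogenation that only erases the alkene. The chosen plan needs five.

Alternative 2: The cut is the C5–C1′ bond, with the chain read as an opened 16-membered carbocycle. The forward key step would be a deconstructive arylation of 1-methylcyclohexadecan-1-ol A3 (from purchased cyclohexadecanone and MeMgBr):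
- An alkoxy radical would be generated by photochemical proton-coupled electron transfer with an acridinium photooxidant.
- β-Scission would give a primary radical that already carries the methyl ketone.
- NiBr2(dme) with 4,4′-di-tert-butyl-2,2′-bipyridine would couple it with purchased 1-bromo-3,5-bis(benzyloxy)benzene to give 17-[3,5-bis(benzyloxy)phenyl]heptadecan-2-one A4, which hydrogenolysis would turn into the target.

This is the shortest plan on paper (three operations). It is set aside on mechanistic grounds. In a strain-free 16-membered ring nothing accelerates β-scission to a primary radical, while transannular 1,5-hydrogen transfer through a six-membered transition state is open from several methylene groups. That transfer is expected to compete and to lead to ring-retained arylation isomers, so the main pathway of the key step is itself in doubt.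

Alternative 3: The cut is the ring bond C5–C6, with an extra carboxyl carbon on C6, as in the biosynthesis. The forward key step would be the aldol aromatization of a tetraketide equivalent:
- The Weinreb amide N-methoxy-N-methyl-16-(2-methyl-1,3-dioxolan-2-yl)hexadecanamide A5 would acylate the dianion of 2,2-dimethyl-6-(2-oxopropyl)-4H-1,3-dioxin-4-one A6.
- This would give the diketo-dioxinone 2,2-dimethyl-6-[19-(2-methyl-1,3-dioxolan-2-yl)-2,4-dioxononadecyl]-4H-1,3-dioxin-4-one A7.
- Thermolysis of A7 in methanol, then Cs2CO3 and acid, would give methyl 2,4-dihydroxy-6-[15-(2-methyl-1,3-dioxolan-2-yl)pentadecyl]benzoate A8.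
- Saponification, decarboxylation and ketal hydrolysis would finish.

The plan also makes ring A from a chain, but it is set aside for three reasons:
- A5 needs a C18 skeleton, one carbon more than 1 supplies, so a homologation is added.
- The carboxyl group that steers the aldol has to be put in and taken out again.
- The polycarbonyl chain has competing cyclization modes (lactonization to a 4-hydroxy-2-pyrone, Claisen closure).

About nine operations would be needed against five.

Key step: step 4

Assumption: 16-bromohexadecanoic acid, 3-ethoxycyclobut-2-en-1-one and ethoxyethyne (as a solution in hexanes) are taken as purchasable; the target has no stereocenter, so no step has to set configuration.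

## Route

Step 1
Reactants: 1 16-bromohexadecanoic acid
Product: 3 17-bromoheptadecan-2-one, via acid chloride 2 (not isolated)
Conditions: (COCl)2, cat. DMF, CH2Cl2, 0 °C to rt, evaporation; then Me2CuLi (3 equiv, from MeLi and CuBr·SMe2), Et2O/THF, −78 °C; aq NH4Cl
Reagents that add atoms: lithium dimethylcuprate, [Li+].C[Cu-]C
Why: Acyl chloride formation under Vilsmeier-type DMF catalysis, then ketone synthesis by acyl substitution with a Gilman cuprate. At −78 °C the cuprate does not add to the ketone formed and does not substitute a primary alkyl bromide, so the reaction should stop at 3 with the C–Br bond intact.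

Step 2
Reactants: 3 17-bromoheptadecan-2-one
Product: 4 2-(15-bromopentadecyl)-2-methyl-1,3-dioxolane
Conditions: HOCH2CH2OH, cat. TsOH·H2O, PhMe, reflux, Dean–Stark
Reagents that add atoms: ethane-1,2-diol, OCCO
Why: Acid-catalysed ketalization driven by azeotropic removal of water. The primary bromide is inert, and the dioxolane masks the only group that a Grignard reagent made from this chain would attack.

Step 3
Reactants: 4 2-(15-bromopentadecyl)-2-methyl-1,3-dioxolane; 5 3-ethoxycyclobut-2-en-1-one
Product: 9 3-(16-oxoheptadecyl)cyclobut-2-en-1-one, via Grignard reagent 6 (not isolated), via cyclobutenol adduct 7 (not isolated), via ketal cyclobutenone 8 (not isolated)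
Conditions: Mg, THF, 45 °C; then 5, THF, −78 °C; 2 M HCl added at −78 °C, then THF/H2O, rt
Reagents that add atoms: water, O
Why: Grignard formation and 1,2-addition to the strained carbonyl of the vinylogous ester 5, which cannot be enolized because its enolate would be a cyclobutadiene. Aqueous acid then ionizes the tertiary allylic alcohol of 7 to an ethoxy-stabilized allyl cation, which water captures at the ethoxy-bearing carbon with loss of ethanol (1,3-carbonyl transposition of Stork–Danheiser type), and the same acid hydrolyses the dioxolane of 8. The stereocenter of 7 is racemic and disappears in the transposition.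

Step 4
Reactants: 9 3-(16-oxoheptadecyl)cyclobut-2-en-1-one; 10 ethoxyethyne
Product: 15 3-ethoxy-5-(16-oxoheptadecyl)phenol, via vinylketene 11 (not isolated), via vinylcyclobutenone 12 (not isolated), via dienylketene 13 (not isolated), via cyclohexadienone 14 (not isolated)
Conditions: 10 (2.5 equiv), PhMe, 80 °C, sealed tube; then K2CO3, MeOH, rt
Reagents that add atoms: none
Why: This is a Danheiser benzannulation, and the closest known reaction type is exactly this union of a 3-alkylcyclobutenone with an alkoxyacetylene to give a resorcinol monoether. At 80 °C the C1–C4 σ bond of 9 opens in a reversible 4π electrocyclic reaction to vinylketene 11, whose ketene C=C adds across the triple bond of 10 in a [2+2] cycloaddition to give 12. Compound 12 opens again (4π, reversible) to dienylketene 13, and only the isomer that holds the ketene carbon and the terminal methylene cis is drained, by thermal disrotatory 6π electrocyclization, to cyclohexadienone 14, which tautomerizes irreversibly to 15. Ring A is therefore closed by a 6π electrocyclization that forms C1–C6 after the [2+2] event has formed C1–C2 and C3–C4, and the four-membered ring of 12 is closed by the ketene–alkyne [2+2] and is only transient. No stereocenter is present in 15, and the single sp3 ring carbon of 12 forms as a racemate and is erased. The step needs one orientation in the [2+2], the ethoxy-bearing alkyne carbon bonding to the ketene α-carbon, and the polarization of the partners secures it: the unsubstituted carbon of the ynol ether is its nucleophilic terminus and the ketene carbonyl carbon is the electrophilic one, so the oxygen of 10 ends up meta to the phenol oxygen and the chain, fixed on the ring of 9, meta to both. The step also needs capture of 11 by 10 to outrun ketene dimerization and acylation of the product phenol, which the excess of 10 provides, and any aryl ester formed is cleaved in the carbonate work-up. The remote methyl ketone has no role, since neither a ketene nor an ynol ether adds to an unactivated ketone without a Lewis acid.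

Step 5
Reactants: 15 3-ethoxy-5-(16-oxoheptadecyl)phenol
Product: 16 Hansfordiol B [5-(16-oxoheptadecyl)benzene-1,3-diol]
Conditions: BBr3 (4 equiv), CH2Cl2, −78 to 0 °C; then H2O
Reagents that add atoms: none
Why: Lewis acid–mediated cleavage of an aryl alkyl ether: BBr3 coordinates the ether oxygen, bromide attacks the ethyl CH2 in an SN2 step, and the aryl borate is hydrolysed on work-up. The ketone is only complexed and should return unchanged, and the molecule has no other acid-labile group.

## Compound list

1 | 16-bromohexadecanoic acid | OC(=O)CCCCCCCCCCCCCCCBr | starting material
2 | 16-bromohexadecanoyl chloride | ClC(=O)CCCCCCCCCCCCCCCBr | intermediate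
3 | 17-bromoheptadecan-2-one | CC(=O)CCCCCCCCCCCCCCCBr | intermediate
4 | 2-(15-bromopentadecyl)-2-methyl-1,3-dioxolane | CC1(CCCCCCCCCCCCCCCBr)OCCO1 | intermediate
5 | 3-ethoxycyclobut-2-en-1-one | CCOC1=CC(=O)C1 | starting material
6 | [15-(2-methyl-1,3-dioxolan-2-yl)pentadecyl]magnesium bromide | CC1(CCCCCCCCCCCCCCC[Mg]Br)OCCO1 | intermediate
7 | 3-ethoxy-1-[15-(2-methyl-1,3-dioxolan-2-yl)pentadecyl]cyclobut-2-en-1-ol (racemic; formed as its bromomagnesium alkoxide) | CCOC1=CC(O)(CCCCCCCCCCCCCCCC2(C)OCCO2)C1 | intermediate
8 | 3-[15-(2-methyl-1,3-dioxolan-2-yl)pentadecyl]cyclobut-2-en-1-one | CC1(CCCCCCCCCCCCCCCC2=CC(=O)C2)OCCO1 | intermediate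
9 | 3-(16-oxoheptadecyl)cyclobut-2-en-1-one | CC(=O)CCCCCCCCCCCCCCCC1=CC(=O)C1 | intermediate
10 | ethoxyethyne | CCOC#C | starting material
11 | 3-(16-oxoheptadecyl)buta-1,3-dien-1-one (vinylketene) | CC(=O)CCCCCCCCCCCCCCCC(=C)C=C=O | intermediate
12 | 3-ethoxy-4-(18-oxononadec-1-en-2-yl)cyclobut-2-en-1-one (racemic) | CC(=O)CCCCCCCCCCCCCCCC(=C)C1C(=O)C=C1OCC | intermediate
13 | (3E)-3-ethoxy-5-(16-oxoheptadecyl)hexa-1,3,5-trien-1-one (dienylketene; ketene carbon and C5 cis across C3=C4) | CC(=O)CCCCCCCCCCCCCCCC(=C)/C=C(OCC)\C=C=O | intermediate
14 | 3-ethoxy-5-(16-oxoheptadecyl)cyclohexa-2,4-dien-1-one | CC(=O)CCCCCCCCCCCCCCCC1=CC(OCC)=CC(=O)C1 | intermediate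
15 | 3-ethoxy-5-(16-oxoheptadecyl)phenol | CC(=O)CCCCCCCCCCCCCCCc1cc(O)cc(OCC)c1 | intermediate
16 | Hansfordiol B, 5-(16-oxoheptadecyl)benzene-1,3-diol | CC(=O)CCCCCCCCCCCCCCCc1cc(O)cc(O)c1 | target

## Step count and least certain steps

Total step count: 5. Longest linear sequence: 5 steps (1 → 3 → 4 → 9 → 15 → 16); 5 and 10 are purchased.

Step 4 (key step). Three processes may compete:
- Bimolecular capture of the transient vinylketene may lose to ketene dimerization or to acylation of phenol already formed.
- The ynol ether may fragment thermally (loss of ethylene) and be depleted before capture.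
- The cascade may stall at the vinylcyclobutenone stage if the second ring opening is slow at 80 °C.

The fallback gives up ring construction and joins the chain to a bought ring. It sets out from 4. Purchased 1-bromo-3,5-dimethoxybenzene would be converted with Mg in THF into (3,5-dimethoxyphenyl)magnesium bromide F1. F1 would be coupled with 4 under Li2CuCl4 catalysis in THF to give 2-[15-(3,5-dimethoxyphenyl)pentadecyl]-2-methyl-1,3-dioxolane F2. Aqueous HCl in THF would release 17-(3,5-dimethoxyphenyl)heptadecan-2-one F3, and BBr3 in CH2Cl2 would remove both methyl groups. The fallback comes back to the route at 16.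

Step 3. Three processes may go wrong:
- The magnesium cyclobutenolate may undergo anion-accelerated electrocyclic ring opening before the acid quench.
- The strained enone may degrade during the time in aqueous acid that the dioxolane needs.
- Wurtz-type homocoupling may erode the Grignard reagent.

The fallback makes the four-membered ring by cycloaddition instead of carbonyl addition and postpones ketal hydrolysis until after aromatization. It sets out from 4. Displacement with LiC≡CH·H2NCH2CH2NH2 in DMSO would give 2-(heptadec-16-yn-1-yl)-2-methyl-1,3-dioxolane F4. A [2+2] cycloaddition with dichloroketene (Cl3CCOCl, Zn–Cu couple, Et2O/DME) would give 4,4-dichloro-3-[15-(2-methyl-1,3-dioxolan-2-yl)pentadecyl]cyclobut-2-en-1-one F5. Zn, AcOH and TMEDA in EtOH would remove both chlorines to give 8, now isolated. Compounds 8 and 10 under the conditions of step 4 would give 3-ethoxy-5-[15-(2-methyl-1,3-dioxolan-2-yl)pentadecyl]phenol F6, and PPTS in wet acetone would free the ketone. The fallback comes back to the route at 15.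

Step 5. Lewis-acid activation of the ketone may lead to aldol-type self-condensation or to hydroxyalkylation of the electron-rich ring, and cleavage of an ethyl ether is slower than that of a methyl ether, so conversion may be incomplete. The fallback brings the second oxygen in as a silyl ether so that fluoride, not a Lewis acid, unveils it. It sets out from 9. Lithium ethynolate F7, generated by oxidation of lithium acetylide with lithium tert-butyl peroxide, would be O-silylated with iPr3SiCl to ethynyloxytri(propan-2-yl)silane F8. Heating 9 with F8 in PhMe, in the siloxyalkyne version of the same benzannulation, would give 17-[3-hydroxy-5-(triisopropylsilyloxy)phenyl]heptadecan-2-one F9. Bu4NF buffered with AcOH in THF would remove the silyl group. The fallback comes back to the route at 16.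

Step 1. Over-addition to the tertiary alcohol may occur if free MeLi is present in the cuprate, and substitution or reduction at the C–Br bond may occur if the temperature rises. The fallback transfers the methyl group through a chelated tetrahedral intermediate instead of a cuprate. It sets out from 2. MeNH(OMe)·HCl and Et3N in CH2Cl2 would give 16-bromo-N-methoxy-N-methylhexadecanamide F10, and MeMgBr in THF at 0 °C would give the ketone. The fallback comes back to the route at 3.

## Further compounds

F1 | step 4 | (3,5-dimethoxyphenyl)magnesium bromide | COc1cc(OC)cc([Mg]Br)c1
F2 | step 4 | 2-[15-(3,5-dimethoxyphenyl)pentadecyl]-2-methyl-1,3-dioxolane | CC1(CCCCCCCCCCCCCCCc2cc(OC)cc(OC)c2)OCCO1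
F3 | step 4 | 17-(3,5-dimethoxyphenyl)heptadecan-2-one | CC(=O)CCCCCCCCCCCCCCCc1cc(OC)cc(OC)c1
F4 | step 3 | 2-(heptadec-16-yn-1-yl)-2-methyl-1,3-dioxolane | CC1(CCCCCCCCCCCCCCCC#C)OCCO1
F5 | step 3 | 4,4-dichloro-3-[15-(2-methyl-1,3-dioxolan-2-yl)pentadecyl]cyclobut-2-en-1-one | CC1(CCCCCCCCCCCCCCCC2=CC(=O)C2(Cl)Cl)OCCO1
F6 | step 3 | 3-ethoxy-5-[15-(2-methyl-1,3-dioxolan-2-yl)pentadecyl]phenol | CC1(CCCCCCCCCCCCCCCc2cc(O)cc(OCC)c2)OCCO1
F7 | step 5 | lithium ethynolate | [Li+].[O-]C#C
F8 | step 5 | ethynyloxytri(propan-2-yl)silane | C#CO[Si](C(C)C)(C(C)C)C(C)C
F9 | step 5 | 17-[3-hydroxy-5-(triisopropylsilyloxy)phenyl]heptadecan-2-one | CC(=O)CCCCCCCCCCCCCCCc1cc(O)cc(O[Si](C(C)C)(C(C)C)C(C)C)c1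
F10 | step 1 | 16-bromo-N-methoxy-N-methylhexadecanamide | CON(C)C(=O)CCCCCCCCCCCCCCCBr
A1 | alternative 1 | [14-(2-methyl-1,3-dioxolan-2-yl)tetradecyl]triphenylphosphonium bromide | CC1(CCCCCCCCCCCCCC[P+](c2ccccc2)(c2ccccc2)c2ccccc2)OCCO1.[Br-]
A2 | alternative 1 | 2-[(14Z)-15-(3,5-dimethoxyphenyl)pentadec-14-en-1-yl]-2-methyl-1,3-dioxolane | CC1(CCCCCCCCCCCCC/C=C\c2cc(OC)cc(OC)c2)OCCO1
A3 | alternative 2 | 1-methylcyclohexadecan-1-ol | CC1(O)CCCCCCCCCCCCCCC1
A4 | alternative 2 | 17-[3,5-bis(benzyloxy)phenyl]heptadecan-2-one | CC(=O)CCCCCCCCCCCCCCCc1cc(OCc2ccccc2)cc(OCc2ccccc2)c1
A5 | alternative 3 | N-methoxy-N-methyl-16-(2-methyl-1,3-dioxolan-2-yl)hexadecanamide | CON(C)C(=O)CCCCCCCCCCCCCCCC1(C)OCCO1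
A6 | alternative 3 | 2,2-dimethyl-6-(2-oxopropyl)-4H-1,3-dioxin-4-one | CC(=O)CC1=CC(=O)OC(C)(C)O1
A7 | alternative 3 | 2,2-dimethyl-6-[19-(2-methyl-1,3-dioxolan-2-yl)-2,4-dioxononadecyl]-4H-1,3-dioxin-4-one | CC1(C)OC(=CC(=O)O1)CC(=O)CC(=O)CCCCCCCCCCCCCCCC2(C)OCCO2
A8 | alternative 3 | methyl 2,4-dihydroxy-6-[15-(2-methyl-1,3-dioxolan-2-yl)pentadecyl]benzoate | COC(=O)c1c(O)cc(O)cc1CCCCCCCCCCCCCCCC2(C)OCCO2
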